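**Retrosynthetic overview**
- The target is a 2,4,6-trisubstituted oxane (O1; C2 aryl; C4 OH; C6 side chain; C1' = side-chain carbinol carbon). The last operations are debenzylation and Tamao–Fleming oxidation of a C1'–Si–O4 bridge, which releases both secondary alcohols at once.
- Key disconnection C6–C1': 6-exo-trig cyclisation of the C6 (anomeric) radical onto an (E)-styrylsilane tethered to O4, closing a temporary 1-oxa-2-silacyclohexane (C4–O4–Si–C1'–C6–C5) across the oxane.
- Enabling feature: on the oxane ring, O4 and the C6 side chain are cis (both axial when the C2 aryl is equatorial), and C1' carries an oxygen one bond beyond the new bond. One silicon atom can therefore span O4 and C1' and is later replaced by the two hydroxyls.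
- The cyclisation precursor comes from a 2-aryl-2,3-dihydro-4H-pyran-4-one by thiol conjugate addition (C6–S radical handle), axial-selective ketone reduction (C4) and O4 silylation.
- Ring order: the oxane first, by asymmetric cyclocondensation of O-benzylvanillin with a siloxydiene (sets C2); the siloxane ring second (key step), opened again by oxidation.

Key step: step 6

Remark on numbering: the oxane numbering above (O1, C2 aryl-bearing, C4, C6, C1') is used for all intermediates.
Assumption: (S)-BINOL is taken as the ligand that gives the (S)-carbinol, by analogy with simple aromatic aldehydes; the sense is to be confirmed on compound 4, and (R)-BINOL is used instead if it proves opposite.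

**Step 1**
Reactants: 1 4-(benzyloxy)-3-methoxybenzaldehyde; 2 (E)-1-methoxy-3-(trimethylsilyloxy)buta-1,3-diene
Product: 4 (2S)-2-[4-(benzyloxy)-3-methoxyphenyl]-2,3-dihydro-4H-pyran-4-one, via silylated Mukaiyama aldol adduct 3 (not isolated)
Conditions: Ti(OiPr)4 (10 mol%), (S)-BINOL (20 mol%), 4 Å MS, Et2O, −20 °C; then TFA, CH2Cl2, 0 °C
Reagents that add atoms: none
Why: BINOL–titanium-catalysed asymmetric Mukaiyama aldol/cyclocondensation (formal hetero-Diels–Alder reaction), in which the chiral Lewis acid shields one aldehyde face so that C2 should be set (S), and TFA then closes the ring by oxa-Michael addition with loss of methanol.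

**Step 2**
Reactants: 4 (2S)-2-[4-(benzyloxy)-3-methoxyphenyl]-2,3-dihydro-4H-pyran-4-one
Product: 5 (2S)-2-[4-(benzyloxy)-3-methoxyphenyl]-6-(phenylsulfanyl)oxan-4-one (C6 epimers, 2,6-trans expected to predominate)
Conditions: PhSH (1.5 equiv), Et3N (10 mol%), CH2Cl2, 0 °C to rt
Reagents that add atoms: thiophenol, Sc1ccccc1
Why: Base-catalysed thia-Michael addition to the vinylogous ester, as known for sugar-derived 2,3-dihydro-4H-pyran-4-ones, should place sulfur at C6; the C6 configuration is immaterial because it is erased in step 6.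

**Step 3**
Reactants: 5 (2S)-2-[4-(benzyloxy)-3-methoxyphenyl]-6-(phenylsulfanyl)oxan-4-one
Product: 6 (2S,4R)-2-[4-(benzyloxy)-3-methoxyphenyl]-6-(phenylsulfanyl)oxan-4-ol (OH axial, trans to the aryl; C6 epimers)
Conditions: LiBH(s-Bu)3, THF, −78 °C; then H2O
Reagents that add atoms: none
Why: Bulky-hydride reduction of a 2,6-disubstituted oxan-4-one proceeds by equatorial attack on the chair with the aryl equatorial (axial approach is further blocked by an axial C6–S bond), which should give the axial C4 alcohol trans to the aryl (4R).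

**Step 4**
Reactants: 7 1-(benzyloxy)-4-ethynylbenzene; 8 chlorodimethylsilane
Product: 9 {(E)-2-[4-(benzyloxy)phenyl]ethenyl}(chloro)dimethylsilane
Conditions: Pt2[(CH2=CHSiMe2)2O]3 (0.1 mol%), P(t-Bu)3, THF, 0 °C to rt; volatiles removed, used crude
Reagents that add atoms: none
Why: Platinum-catalysed syn hydrosilylation of a terminal aryl alkyne, made anti-Markovnikov by the bulky phosphine, should give the (E)-β-silylstyrene; the alkene geometry is not critical because it is lost in step 6.

**Step 5**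
Reactants: 6 (2S,4R)-2-[4-(benzyloxy)-3-methoxyphenyl]-6-(phenylsulfanyl)oxan-4-ol; 9 {(E)-2-[4-(benzyloxy)phenyl]ethenyl}(chloro)dimethylsilane
Product: 10 {(E)-2-[4-(benzyloxy)phenyl]ethenyl}({(2S,4R)-2-[4-(benzyloxy)-3-methoxyphenyl]-6-(phenylsulfanyl)oxan-4-yl}oxy)dimethylsilane
Conditions: imidazole (2 equiv), DMAP (cat.), CH2Cl2, 0 °C to rt; filtration through Et3N-deactivated silica
Reagents that add atoms: none
Why: Standard silyl ether formation from a chlorosilane at the only free (axial) hydroxyl attaches the styrylsilane tether to O4 without touching any stereocentre.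

**Step 6**
Reactants: 10 {(E)-2-[4-(benzyloxy)phenyl]ethenyl}({(2S,4R)-2-[4-(benzyloxy)-3-methoxyphenyl]-6-(phenylsulfanyl)oxan-4-yl}oxy)dimethylsilane
Product: 11 (1R,4R,5S,7S)-7-[4-(benzyloxy)-3-methoxyphenyl]-4-{[4-(benzyloxy)phenyl]methyl}-3,3-dimethyl-2,6-dioxa-3-silabicyclo[3.3.1]nonane (the oxane bridged from O4 to C6 by –SiMe2–C1'H(CH2Ar)–)
Conditions: Bu3SnH (1.3 equiv) and AIBN (0.2 equiv) by syringe pump over 8 h, PhMe (5 mM), 110 °C; short silica pad
Reagents that add atoms: none
Why: Bu3Sn• removes the PhS group from C6 of either epimer of 10 to give one anomeric (α-oxy) radical, which adds 6-exo-trig to the silicon-bearing carbon of the O4-tethered styrylsilane, and the resulting benzylic radical is quenched by Bu3SnH. The closest known reaction type is the temporary-silicon-connection radical C-glycosylation, in which an anomeric radical cyclises onto a vinyl- or alkynylsilyl ether of a ring hydroxyl and the C–Si bond is oxidised afterwards. The ring closed is the 1-oxa-2-silacyclohexane C4–O4–Si–C1'–C6–C5 (6-exo-trig), which bridges the oxane as a 2,6-dioxa-3-silabicyclo[3.3.1]nonane. C6 is controlled by the tether: with the aryl equatorial the C4–O bond is axial, and the silicon-bound carbon can reach C6 only along the axial direction on that same face, so the new bond should be cis to O4 and trans to the aryl whatever the C6 ratio of 10. C1' is controlled by the shape of the bridged transition state: a chair oxasilane would drive silicon and its inward methyl into the axial H–C2, so a sofa-to-boat closure is expected in which the styryl carbon lies outside the bicycle beside H–C6 and not over ring O1, which corresponds to (1'R) after retentive oxidation; E and Z alkene should converge because the geometry is lost in the benzylic radical. The step needs exo over 7-endo closure (secured by benzylic stabilisation of the exo radical) and cyclisation over premature reduction (secured by slow hydride addition at high dilution).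

**Step 7**
Reactants: 11 (1R,4R,5S,7S)-7-[4-(benzyloxy)-3-methoxyphenyl]-4-{[4-(benzyloxy)phenyl]methyl}-3,3-dimethyl-2,6-dioxa-3-silabicyclo[3.3.1]nonane
Product: 12 (2S,4R,6S)-2-[4-(benzyloxy)-3-methoxyphenyl]-6-{(1R)-2-[4-(benzyloxy)phenyl]-1-hydroxyethyl}oxan-4-ol
Conditions: 30% aq. H2O2, KF, KHCO3, THF/MeOH (1:1), rt to 40 °C; then aq. Na2S2O3
Reagents that add atoms: hydrogen peroxide, OO
Why: Tamao–Fleming oxidation of the alkoxydialkylsilane moves C1' from silicon to oxygen with retention, which should give the (1'R) carbinol, and hydrolysis of the Si–O bonds frees O4.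

**Step 8**
Reactants: 12 (2S,4R,6S)-2-[4-(benzyloxy)-3-methoxyphenyl]-6-{(1R)-2-[4-(benzyloxy)phenyl]-1-hydroxyethyl}oxan-4-ol
Product: 13 (2S,4R,6S)-2-(4-hydroxy-3-methoxyphenyl)-6-[(1R)-1-hydroxy-2-(4-hydroxyphenyl)ethyl]oxan-4-ol (CNP0116327.3)
Conditions: H2 (1 atm), 10% Pd/C, EtOAc/EtOH, rt
Reagents that add atoms: none
Why: Catalytic hydrogenolysis should cleave the two aryl benzyl ethers much faster than the ring benzylic C2–O bond and affects no stereocentre.

**Compound list**
1 | 4-(benzyloxy)-3-methoxybenzaldehyde | COc1cc(C=O)ccc1OCc1ccccc1 | starting material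
2 | (E)-1-methoxy-3-(trimethylsilyloxy)buta-1,3-diene | CO/C=C/C(=C)O[Si](C)(C)C | starting material
3 | (1E,5S)-5-[4-(benzyloxy)-3-methoxyphenyl]-1-methoxy-5-(trimethylsilyloxy)pent-1-en-3-one | COc1cc([C@@H](O[Si](C)(C)C)CC(=O)/C=C/OC)ccc1OCc1ccccc1 | intermediate
4 | (2S)-2-[4-(benzyloxy)-3-methoxyphenyl]-2,3-dihydro-4H-pyran-4-one | COc1cc([C@@H]2CC(=O)C=CO2)ccc1OCc1ccccc1 | intermediate
5 | (2S)-2-[4-(benzyloxy)-3-methoxyphenyl]-6-(phenylsulfanyl)oxan-4-one (C6 epimers) | COc1cc([C@@H]2CC(=O)CC(Sc3ccccc3)O2)ccc1OCc1ccccc1 | intermediate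
6 | (2S,4R)-2-[4-(benzyloxy)-3-methoxyphenyl]-6-(phenylsulfanyl)oxan-4-ol (C6 epimers) | COc1cc([C@@H]2C[C@@H](O)CC(Sc3ccccc3)O2)ccc1OCc1ccccc1 | intermediate
7 | 1-(benzyloxy)-4-ethynylbenzene | C#Cc1ccc(OCc2ccccc2)cc1 | starting material
8 | chlorodimethylsilane | C[SiH](C)Cl | starting material
9 | {(E)-2-[4-(benzyloxy)phenyl]ethenyl}(chloro)dimethylsilane | C[Si](C)(Cl)/C=C/c1ccc(OCc2ccccc2)cc1 | intermediate
10 | {(E)-2-[4-(benzyloxy)phenyl]ethenyl}({(2S,4R)-2-[4-(benzyloxy)-3-methoxyphenyl]-6-(phenylsulfanyl)oxan-4-yl}oxy)dimethylsilane | COc1cc([C@@H]2C[C@@H](O[Si](C)(C)/C=C/c3ccc(OCc4ccccc4)cc3)CC(Sc3ccccc3)O2)ccc1OCc1ccccc1 | intermediate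
11 | (1R,4R,5S,7S)-7-[4-(benzyloxy)-3-methoxyphenyl]-4-{[4-(benzyloxy)phenyl]methyl}-3,3-dimethyl-2,6-dioxa-3-silabicyclo[3.3.1]nonane | COc1cc([C@@H]2C[C@@H]3C[C@H](O2)[C@@H](Cc4ccc(OCc5ccccc5)cc4)[Si](C)(C)O3)ccc1OCc1ccccc1 | intermediate
12 | (2S,4R,6S)-2-[4-(benzyloxy)-3-methoxyphenyl]-6-{(1R)-2-[4-(benzyloxy)phenyl]-1-hydroxyethyl}oxan-4-ol | COc1cc([C@@H]2C[C@@H](O)C[C@@H]([C@H](O)Cc3ccc(OCc4ccccc4)cc3)O2)ccc1OCc1ccccc1 | intermediate
13 | (2S,4R,6S)-2-(4-hydroxy-3-methoxyphenyl)-6-[(1R)-1-hydroxy-2-(4-hydroxyphenyl)ethyl]oxan-4-ol | COc1cc([C@@H]2C[C@@H](O)C[C@@H]([C@H](O)Cc3ccc(O)cc3)O2)ccc1O | target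

**Step count and risks**
Total step count: 8. Longest linear sequence: 7 steps (1, 2, 3, 5, 6, 7, 8).

Step 6 (key step). What may go wrong: poor facial selectivity at C1' (the two sofa-like closures differ only in whether the styryl carbon sits beside H–C6 or over O1), slow abstraction of the phenylsulfanyl group, and reduction of the anomeric radical before it cyclises. The fallback sets out from 6 and 7 and comes back at 12; it takes the C1' configuration out of the cyclisation and sets it afterwards by substrate control. Alkyne 7 is deprotonated (n-BuLi, THF, −78 °C) and added to excess Me2SiCl2 to give chloro{[4-(benzyloxy)phenyl]ethynyl}dimethylsilane F1, which silylates 6 (imidazole, CH2Cl2) to give ({(2S,4R)-2-[4-(benzyloxy)-3-methoxyphenyl]-6-(phenylsulfanyl)oxan-4-yl}oxy){[4-(benzyloxy)phenyl]ethynyl}dimethylsilane F2. Bu3SnH/AIBN should then close the same oxasilane by the faster 6-exo-dig mode (α-aryl vinyl radical, reduced by the stannane) to the bicyclic alkenylsiloxane (1R,5S,7S)-7-[4-(benzyloxy)-3-methoxyphenyl]-4-{[4-(benzyloxy)phenyl]methylidene}-3,3-dimethyl-2,6-dioxa-3-silabicyclo[3.3.1]nonane F3, whose alkene geometry does not matter. Tamao–Fleming oxidation (H2O2, KF, KHCO3) should convert the alkenyl–silicon bond into a ketone and free O4, giving 1-{(2S,4R,6S)-6-[4-(benzyloxy)-3-methoxyphenyl]-4-hydroxyoxan-2-yl}-2-[4-(benzyloxy)phenyl]ethan-1-one F4. Zn(BH4)2 (Et2O, −20 °C) should reduce F4 under chelation control: zinc bridges ring O1 and the carbonyl oxygen, and hydride enters from the face away from C5 and the axial O4, giving the 1,2-anti (1'R) carbinol, which is 12.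

Step 2. What may go wrong: reversal of the thiol addition and β-elimination of the ring alkoxide (ring opening) under the amine base, so that the adduct is not obtained cleanly. The fallback sets out from 4 and comes back at 6; the C6 heteroatom is introduced first as an O-acetal by mass action and exchanged for sulfur only after the ketone is gone. PPTS in MeOH should add methanol to the vinylogous ester to give (2S)-2-[4-(benzyloxy)-3-methoxyphenyl]-6-methoxyoxan-4-one F5. LiBH(s-Bu)3 (THF, −78 °C) should give the axial alcohol (2S,4R)-2-[4-(benzyloxy)-3-methoxyphenyl]-6-methoxyoxan-4-ol F6. PhSH/BF3·OEt2 (CH2Cl2, −78 °C) then exchanges the anomeric methoxy group for phenylsulfanyl through the oxocarbenium ion (2-deoxy-thioglycosidation) to give 6.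

Step 1. What may go wrong: incomplete cyclocondensation of the donor-substituted, deactivated aldehyde, and erosion of enantiopurity by acid-promoted ionisation of the benzylic C2–O bond of the vinylogous ester during the TFA stage. The fallback sets out from 1 and comes back at 6; the oxane is assembled as a δ-lactone and no dihydropyranone or strong acid is involved. Ti(OiPr)4/BINOL-catalysed vinylogous Mukaiyama aldol of 1 with 1-methoxy-1,3-bis(trimethylsilyloxy)buta-1,3-diene, followed by mild desilylation, should give methyl (5S)-5-[4-(benzyloxy)-3-methoxyphenyl]-5-hydroxy-3-oxopentanoate F7. Narasaka–Prasad reduction (Et2BOMe, NaBH4, THF/MeOH, −78 °C) should give the syn-diol methyl (3R,5S)-5-[4-(benzyloxy)-3-methoxyphenyl]-3,5-dihydroxypentanoate F8. PPTS in warm toluene lactonises it to the trans-lactone (4R,6S)-6-[4-(benzyloxy)-3-methoxyphenyl]-4-hydroxyoxan-2-one F9, where recrystallisation may raise the enantiomeric purity. i-Bu2AlH (2.2 equiv, CH2Cl2, −78 °C) should give the lactol (4R,6S)-6-[4-(benzyloxy)-3-methoxyphenyl]oxane-2,4-diol F10. Redox condensation with PhSSPh/PBu3 then replaces the anomeric hydroxyl by phenylsulfanyl and gives 6.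

**Further compounds**
F1 | step 6 | chloro{[4-(benzyloxy)phenyl]ethynyl}dimethylsilane | C[Si](C)(Cl)C#Cc1ccc(OCc2ccccc2)cc1
F2 | step 6 | ({(2S,4R)-2-[4-(benzyloxy)-3-methoxyphenyl]-6-(phenylsulfanyl)oxan-4-yl}oxy){[4-(benzyloxy)phenyl]ethynyl}dimethylsilane | COc1cc([C@@H]2C[C@@H](O[Si](C)(C)C#Cc3ccc(OCc4ccccc4)cc3)CC(Sc3ccccc3)O2)ccc1OCc1ccccc1
F3 | step 6 | (1R,5S,7S)-7-[4-(benzyloxy)-3-methoxyphenyl]-4-{[4-(benzyloxy)phenyl]methylidene}-3,3-dimethyl-2,6-dioxa-3-silabicyclo[3.3.1]nonane (E/Z mixture) | COc1cc([C@@H]2C[C@@H]3C[C@H](O2)C(=Cc4ccc(OCc5ccccc5)cc4)[Si](C)(C)O3)ccc1OCc1ccccc1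
F4 | step 6 | 1-{(2S,4R,6S)-6-[4-(benzyloxy)-3-methoxyphenyl]-4-hydroxyoxan-2-yl}-2-[4-(benzyloxy)phenyl]ethan-1-one | COc1cc([C@@H]2C[C@@H](O)C[C@@H](C(=O)Cc3ccc(OCc4ccccc4)cc3)O2)ccc1OCc1ccccc1
F5 | step 2 | (2S)-2-[4-(benzyloxy)-3-methoxyphenyl]-6-methoxyoxan-4-one (C6 epimers) | COc1cc([C@@H]2CC(=O)CC(OC)O2)ccc1OCc1ccccc1
F6 | step 2 | (2S,4R)-2-[4-(benzyloxy)-3-methoxyphenyl]-6-methoxyoxan-4-ol (C6 epimers) | COc1cc([C@@H]2C[C@@H](O)CC(OC)O2)ccc1OCc1ccccc1
F7 | step 1 | methyl (5S)-5-[4-(benzyloxy)-3-methoxyphenyl]-5-hydroxy-3-oxopentanoate | COC(=O)CC(=O)C[C@H](O)c1ccc(OCc2ccccc2)c(OC)c1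
F8 | step 1 | methyl (3R,5S)-5-[4-(benzyloxy)-3-methoxyphenyl]-3,5-dihydroxypentanoate | COC(=O)C[C@H](O)C[C@H](O)c1ccc(OCc2ccccc2)c(OC)c1
F9 | step 1 | (4R,6S)-6-[4-(benzyloxy)-3-methoxyphenyl]-4-hydroxyoxan-2-one | O=C1C[C@H](O)C[C@@H](c2ccc(OCc3ccccc3)c(OC)c2)O1
F10 | step 1 | (4R,6S)-6-[4-(benzyloxy)-3-methoxyphenyl]oxane-2,4-diol (anomers) | OC1C[C@H](O)C[C@@H](c2ccc(OCc3ccccc3)c(OC)c2)O1
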